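1. Late on, the elm curve had bent: it gained 0.6 percentage points between 8.00 min and 10.0 min, after 6.3% in its first 2.00 min. I wanted to know what that bend means for two new flasks.

| setting | elm | birch | amber | violet |
|---|---|---|---|---|
| starting material | 0.10 M | 0.10 M | 0.10 M | 0.10 M |
| coupling partner | 0.11 M | 0.11 M | 0.110 M | 0.110 M |
| free catalyst | 3.4 mM | 3.7 mM | 2.3 mM | 3.0 mM |
| remark | run made earlier | run made earlier |  |  |
| time |  |  | 15 min | 8.0 min |

| run | time / min | target / % |
|---|---|---|
| elm | 2.00 | 6.3 |
| elm | 4.00 | 9.6 |
| elm | 5.00 | 11.4 |
| elm | 8.00 | 13.5 |
| elm | 10.0 | 14.1 |
| birch | 0.667 | 2.4 |
| birch | 2.00 | 7.2 |
| birch | 4.00 | 10.8 |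
| birch | 6.00 | 12.6 |
| birch | 8.00 | 13.7 |
| birch | 10.0 | 14.2 |

(standard deviation of a reading: 0.5 percentage points)
- percent here means starting material units held: one side product counts as two
- what is said of by-product includes idle complex
- steps under discussion: catalyst intermediate A -> catalyst intermediate B; catalyst intermediate B <-> by-product + catalyst intermediate C; catalyst intermediate D <-> free catalyst + target; free catalyst + by-product <-> idle complex; coupling partner + free catalyst -> catalyst intermediate A; starting material + target -> side product; starting material + catalyst intermediate C -> catalyst intermediate D
* which one finishes higher in amount of target, in percent of the starting material charged ("neither" within 2 percentage points) (amber / violet / neither)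
* amount of target at the end, in percent of the starting material charged, amber
* amount of target at the end, in percent of the starting material charged, violet

2. Each round releases by-product, and free catalyst binds by-product as idle complex. I supposed that the catalyst still working goes as its charge over the by-product, and that by-product grows with target. Rate then goes as catalyst over target, so target fraction squared grows as catalyst fraction (of the starting material) times time.

3. I therefore took target fraction squared over that product, averaged over elm and birch. It was 0.0652 /min at 8.00 min and 0.0565 /min at 10.0 min. I took this fall as the leak of target to side product, though each reading carries a scatter of 0.5 points, so the figure is soft.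

4. Continuing the fall at the same ratio gave the late constant for 15 min, 0.0395 /min.

5. My reckoning gave amber 11.7%. Violet, at a time both runs read, gave 12.5%. The gap is under 2 points, so I said neither.

6. The forecast said neither, with amber 13.3% and violet 12.8%, on the ground that “catalyst × time is a fair scaling variable”. It puts amber above violet, where I put amber below.

7. The flasks gave neither: amber 12.0%, violet 12.3%.

    catalyst intermediate A → catalyst intermediate B (k = 0.119 /s)
    catalyst intermediate B ⇌ by-product + catalyst intermediate C (K = 0.107 M, k = 0.109 /s)
    catalyst intermediate D ⇌ free catalyst + target (K = 0.0109 M, k = 0.667 /s)
    free catalyst + by-product ⇌ idle complex, settled at all times (K = 685 /M)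
    coupling partner + free catalyst → catalyst intermediate A (k = 1.10 /M/s)
    starting material + target → side product (k = 0.0126 /M/s)
    starting material + catalyst intermediate C → catalyst intermediate D (k = 1.51 /M/s)

8. Amber's own end gives a late constant of 0.0421 /min, against my 0.0395 /min. In amber, the half-life of coupling partner by its step with free catalyst was 82 min at 15.0 min, longer than the run, and 81% of that charge was left. Amber's target stood at 18.5% at 150 min, higher than at the asked time.

9. For a neighbour of amber, charged with 9.20 mM of free catalyst and otherwise the same, the late constant gives 23.3%. The flask gave 28.6%.

The runs stem from a simulated flask for an exercise; the scatter is artificial.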